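**Retrosynthetic overview**
1. Target 5 comes from benzyl ether 4 by O-debenzylation (last step).
2. Key disconnection of 4 cuts the CH2–C(=O) bond and the C(=O)–O bond at once: styrene 2 + CO + alcohol 3 (Pd–H hydroalkoxycarbonylation, anti-Markovnikov). No carboxylic acid is ever made or esterified.
3. Styrene 2 comes from aldehyde 1 by Wittig methylenation. Benzyl is the phenol mask because an aryl acetate would transesterify with 3 under the acid co-catalyst and a free vinylphenol would polymerise.
4. No ring is formed; the only ring (benzene) is bought in 1. There is no stereocentre to set.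

Assumption: the target is achiral (no stereocentre, no stereogenic double bond), so "single enantiomer" adds no requirement; the alkyl chain is read as unbranched nonadecyl (C19).

**Route**

Step 1
Reactants: 1 para-benzyloxybenzaldehyde [4-(benzyloxy)benzaldehyde]
Product: 2 para-benzyloxystyrene [1-(benzyloxy)-4-ethenylbenzene]
Conditions: Ph3PCH3Br (1.2 equiv), KOtBu (1.2 equiv), THF, 0 °C → rt
Reagents that add atoms: methyltriphenylphosphonium bromide, C[P+](c1ccccc1)(c1ccccc1)c1ccccc1.[Br-]
Why: Wittig olefination, in which the non-stabilised ylide Ph3P=CH2 adds to the non-enolisable aryl aldehyde and the oxaphosphetane collapses to the terminal alkene and Ph3P=O; the benzyl ether is inert to KOtBu and no stereocentre or alkene geometry arises.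

Step 2
Reactants: 2 para-benzyloxystyrene (1.2 equiv); 3 nonadecan-1-ol (1.0 equiv)
Product: 4 nonadecyl 3-[4-(benzyloxy)phenyl]propanoate
Conditions: Pd(OAc)2 (1 mol%), dtbpx [1,2-bis(di-tert-butylphosphinomethyl)benzene] (4 mol%), MsOH (5 mol%), CO (30 bar), PhMe (1 M), 80 °C
Reagents that add atoms: carbon monoxide, [C-]#[O+]
Why: Pd-catalysed hydroalkoxycarbonylation (hydroesterification, hydride cycle), in which [(dtbpx)Pd–H]+ adds to the styrene, the bulky chelating bis(di-tert-butylphosphine) steers the sequence through the linear alkyl–Pd, CO inserts to give the acyl–Pd and alcohol 3 cleaves it, so every atom of 2, 3 and CO ends up in 4; no stereocentre is formed.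

Step 3
Reactants: 4 nonadecyl 3-[4-(benzyloxy)phenyl]propanoate
Product: 5 nonadecyl 3-(4-hydroxyphenyl)propanoate (target)
Conditions: H2 (1 atm), 10% Pd/C, EtOAc–EtOH (1:1), rt
Reagents that add atoms: none
Why: Catalytic hydrogenolysis of the benzylic C–O bond on Pd/C frees the phenol under neutral conditions that leave the saturated alkyl ester and the arene untouched; no stereocentre is involved.

**Compound list**
1 | para-benzyloxybenzaldehyde [4-(benzyloxy)benzaldehyde] | O=Cc1ccc(OCc2ccccc2)cc1 | starting material
2 | para-benzyloxystyrene [1-(benzyloxy)-4-ethenylbenzene] | C=Cc1ccc(OCc2ccccc2)cc1 | intermediate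
3 | nonadecan-1-ol | CCCCCCCCCCCCCCCCCCCO | starting material
4 | nonadecyl 3-[4-(benzyloxy)phenyl]propanoate | CCCCCCCCCCCCCCCCCCCOC(=O)CCc1ccc(OCc2ccccc2)cc1 | intermediate
5 | nonadecyl 3-(4-hydroxyphenyl)propanoate | CCCCCCCCCCCCCCCCCCCOC(=O)CCc1ccc(O)cc1 | target

**Step count and risks**
Total step count: 3. Longest linear sequence: 3 (1 → 2 → 4 → 5; alcohol 3 enters at step 2).

Steps most likely to fail, in order of risk: step 2, step 3, step 1.

Step 2 is the real risk. Styrenes can give 5–20% of the branched 2-arylpropanoate even with dtbpx, and that isomer is hard to separate from a waxy ester (recrystallisation from hexane/EtOH is the planned purification). The electron-rich styrene can also oligomerise or add 3 in the Markovnikov sense under the acid co-catalyst. With only one equivalent of a long-chain alcohol, alcoholysis of the acyl–Pd may be slow enough for CO/styrene co-oligomers to form. The fallback sets out from 3 and uses 2. Alcohol 3 is acylated with acryloyl chloride (Et3N, CH2Cl2, 0 °C) to nonadecyl prop-2-enoate F1. Cross-metathesis of F1 with an excess of 2 (Hoveyda–Grubbs 2nd-generation catalyst, 2.5 mol%, CH2Cl2, 40 °C) gives nonadecyl (2E)-3-[4-(benzyloxy)phenyl]prop-2-enoate F2 with loss of ethylene. The regiochemistry is then fixed by the acrylate. Under the unchanged step 3 conditions (H2, Pd/C), F2 loses the C=C bond and the benzyl group together, so the fallback comes back to the route at 5.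

Step 3 is normally reliable. It could stall if traces of phosphine or sulfonic acid carried over from step 2 poison the Pd/C, or if the waxy ester is poorly soluble at room temperature. The fallback sets out from 4 and replaces the metal-surface reduction with a Lewis-acid ether cleavage: BCl3 (2 equiv) and pentamethylbenzene (3 equiv) as benzyl-cation scavenger, CH2Cl2, −78 °C, water quench. The alkyl ester survives at this temperature and the fallback comes back at 5. It makes no new compound (F0).

Step 1 is the least likely to fail. Incomplete ylide formation or a difficult separation from Ph3P=O would be the causes. The fallback sets out from 1. Addition of MeMgBr (THF, 0 °C, aqueous quench) gives racemic 1-[4-(benzyloxy)phenyl]ethan-1-ol F3. Acid-catalysed dehydration (cat. p-TsOH, PhMe, reflux, Dean–Stark, trace BHT) gives the styrene and removes the temporary stereocentre, so the fallback comes back to the route at 2.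

**Further compounds**
F1 | step 2 | nonadecyl prop-2-enoate | CCCCCCCCCCCCCCCCCCCOC(=O)C=C
F2 | step 2 | nonadecyl (2E)-3-[4-(benzyloxy)phenyl]prop-2-enoate | CCCCCCCCCCCCCCCCCCCOC(=O)/C=C/c1ccc(OCc2ccccc2)cc1
F0 | step 3 | none | none
F3 | step 1 | 1-[4-(benzyloxy)phenyl]ethan-1-ol (racemic) | CC(O)c1ccc(OCc2ccccc2)cc1
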